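(The numbers in the tables are simulated from invented constants; the scatter is artificial.)

At early times the north-west flask lost 20.5% of its starting complex in the first hour and the west flask 8.50%. That is more in the north-west flask, which has the higher concentrations at the same equivalents, so we take the loss to follow the concentration of incoming ligand.

| setting | north-west | west | ochre | green | grey |
|---|---|---|---|---|---|
| starting complex | 22 mM | 7.5 mM | 15 mM | 15 mM | 15 mM |
| incoming ligand | 0.80 equiv | 0.80 equiv | 0.800 equiv | 1.00 equiv | 4.00 equiv |
| remark | run made earlier | run made earlier |  |  |  |
| time |  |  | 3.0 d | 3.0 d | 3.0 d |

- north-west (time / h: complex with one exchanged / %, starting complex / %): 1.00: 19.2, 79.5; 2.00: 31.7, 67.5; 3.00: 39.2, 59.0; 5.00: 48.0, 48.3; 8.00: 53.9, 40.3; 15.0: 59.7, 32.7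
- west (time / h: complex with one exchanged / %, starting complex / %): 1.00: 8.7, 91.5; 2.00: 14.8, 85.5; 3.00: 19.9, 80.5; 5.00: 28.8, 71.5; 8.00: 37.6, 61.1; 15.0: 50.4, 48.0

(scatter of a reading: 0.5 percentage points)

- steps under discussion: starting complex + incoming ligand <-> leaving ligand + complex with one exchanged; complex with one exchanged + incoming ligand <-> leaving ligand + complex with two exchanged; complex with two exchanged + incoming ligand <-> leaving ligand + complex with three exchanged; complex with three exchanged + incoming ligand <-> leaving ligand + complex with four exchanged; leaving ligand -> by-product carried off; incoming ligand -> decomposition product; leaving ligand + complex with one exchanged -> side product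

We take that concentration to stand in two forward rates: making complex with one exchanged, as ligand times starting complex, and carrying it on, as ligand times complex with one exchanged. Ligand cancels in their ratio. What remains is the carry-on ratio, the rate constant of carrying on over that of making, the inverse of the selectivity factor. To first order in that ratio:

missing share = carry-on ratio × (ln(charged/left) − share of complex with one exchanged)

The last north-west reading, with 7.60% missing, counts whatever is missing from these two complexes as carried on, and so gives, as a reading with its scatter,

carry-on ratio = 0.146

West gives 0.0696, but from a gap of 1.60%, smaller than north-west's, so we carry the north-west value. Our reckoning, with "left" the fraction of starting complex remaining, is: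

share of complex with one exchanged = (left^ratio − left)/(1 − ratio)

1. final complex with one exchanged, as a percentage of the starting complex charged, for each flask in turn (ochre, green, grey)

The forecast gives 62%, 68% and 1%, the last because at 4.00 equiv complex with one exchanged is “almost fully carried on”. Its carry-on ratio is 0.18, where ours is 0.146.

The ochre, green and grey flasks give 64.1%, 71.0% and 12.5%.

    starting complex + incoming ligand ⇌ leaving ligand + complex with one exchanged (K = 11.0, k = 14.9 /M/h)
    complex with one exchanged + incoming ligand ⇌ leaving ligand + complex with two exchanged (K = 1.72, k = 1.21 /M/h)
    complex with two exchanged + incoming ligand ⇌ leaving ligand + complex with three exchanged (K = 6.70, k = 27.5 /M/h)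
    complex with three exchanged + incoming ligand ⇌ leaving ligand + complex with four exchanged (K = 1.30, k = 39.9 /M/h)
    leaving ligand → by-product carried off (k = 0.293 /h)
    incoming ligand → decomposition product (k = 4.61 × 10⁻⁵ /h)
    leaving ligand + complex with one exchanged → side product (k = 1.96 /M/h)

In the grey flask, complex with one exchanged stood at 25.0% after 1.50 d and 12.5% after 3.00 d, with 21.3% of the incoming ligand's own charge left. The carry-on ratio, with 28% of starting complex left in ochre, gives 64.4% against 64.1%. In green, with 16% left, it gives 70.9% against 71.0%.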